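## Structural features

Lespecyrtin E3 (18) is a pterocarpan. Aromatic ring A is fused to the dihydropyran ring B (O5, C6, C6a, C11a, C11b, C4a). Ring B shares the C6a–C11a bond with the dihydrofuran ring C (C6a, C6b, C10a, O11, C11a), which is fused to aromatic ring D. A 2,2-dimethyl-2H-pyran (ring E) is fused to ring D across C7–C8, with its oxygen on C8. Ring A carries a prenyl group at C2 and a hydroxyl at C3. Ring D is hexasubstituted, with a hydroxyl at C9 and a prenyl group at C10 wedged between C9–OH and the O11-bearing C10a.

The only stereocentres are the adjacent C6a and C11a, cis-fused and both R. C11a is a benzylic ether carbon para to the C3 hydroxyl and ortho to O5. It ionises easily, and because the six/five ring fusion is comfortable only when cis, its configuration follows from C6a when ring C closes. The real stereochemical problem is therefore C6a alone, a tertiary benzylic carbon bonded to a di-ortho-substituted aryl group.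

Fragile elements are the two prenyl groups ortho to phenols (acid-induced chroman formation), the chromene alkene, the oxidation-prone oxygenated rings and the acid-labile C11a–O11 bond. The second difficulty is the regiocontrolled construction of ring D, in which all six positions differ.

The key step uses the fact that C6 is an unsubstituted methylene between O5 and C6a. Ring B therefore maps onto an O5=C6H2 cation on ring A and a C6a=C11a enol ether attached to ring D.

## Logic of the disconnections

18 is opened at O11–C11a and the three phenols are masked as silyl ethers, which leads through 17 to 16. C11a is the one carbon that can be ionised at will, so closing ring C last makes its configuration a consequence of C6a. This removes ring C and one stereocentre from the problem. The forward step must ionise the C11a methyl ether gently enough that H6a is not lost and the ortho-prenyl phenols are not cyclised.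

16 is cut at C6–C6a and C11a–C11b, giving 6 and 15. Both bonds belong to ring B, and the cut divides the molecule into its two aromatic halves, with C6 supplied by a protecting-group carbon. Only C6a has to be controlled. The forward step must choose one face of the enol ether carbon, the enol ether must outcompete three other alkenes, the closure must go to C11b and not to C4, and the intermediate oxocarbenium ion must close before it loses H6a.

15 is cut at the C6a=C11a double bond to give 14. This is a one-carbon homologation of an aromatic aldehyde, and it returns to the oxidation level already present in 7. The forward step must deliver one alkene geometry, because a chiral counteranion cannot be expected to read the two geometries alike.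

14 is desilylated to 13. In 13 the bond between C7 and the chromene carbon, and the bond between C10 and the prenyl methylene, are traced back through 12 to two aryl ether O–C bonds in 11. Both carbon substituents sit ortho to an oxygen and can be delivered from that oxygen by sigmatropic shifts. Two C–C bonds on a crowded ring become two O-alkylations, and direct electrophilic chromene annulation, which would go to C10, is avoided. Each ether must have a single free ortho position, which holds because the other ortho position is oxygen-bearing in both cases. The allyl ether must be the 1,1-dimethylallyl isomer so that the shift gives a normal prenyl group.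

11 is cut at O8–C to give 10 and 8. 10 is the semihydrogenation product of 9, and 9 is cut at O9–C to give 7 and 8. The three hydroxyls of 7 differ in reactivity toward O-alkylation: O9–H, para to the formyl group, reacts first, then O8–H, and the chelated O10a–H last. One C5 reagent therefore serves twice. The first ether must be reduced before the second is introduced, so that the two C5 units differ, and each etherification needs stoichiometric control.

6 is cut at the aryl–CH2 bond at C2 to give 3 and 4 (through 5). 3 is cut at O–Si to give 2, and 2 at O–CH2 to give 1. The bromine of 1 marks C2, so ring A comes from three commercial components. The forward steps must transfer the prenyl group in its linear form and must tell the two hydroxyls of 1 apart.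

## Other disconnections considered

Alternative 1: The cut is C6a–C11a.
- **Forward step:** The ring D aryldiazoacetate A1, whose C10a oxygen carries the ring A benzyl group, would be decomposed by Rh2(S-PTTL)4 (divalent rhodium). The donor/acceptor carbene inserts into the benzylic C–H bond next to O11 and gives the cis-dihydrobenzofuran ester A2.
- **In its favour:** Carbene insertion into benzylic ether C–H bonds with this catalyst family is an established enantioselective route to cis-2-aryl-2,3-dihydrobenzofuran-3-carboxylates. It fixes C6a and C11a together with the correct cis relation. On precedent, and on the number of stereocentres set by the catalyst, it is better than the chosen plan.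
- **Against it here:** A2 lacks rings B and E. The ester must be reduced, and two MOM ethers must be removed with acid from a compound whose C11a–O11 bond is a 2,4-dioxygenated benzylic ether. Ring B must then be closed by Mitsunobu etherification and ring E built on O8 and C7. The cis ester can epimerise at C6a, and the carbene must ignore two prenyl alkenes and an electron-rich ring A.
- **Comparison:** On structure, the alternative forms the most acid-sensitive bond first and carries it through many steps, whereas the chosen plan forms it last. On mechanism, both rely on a chiral catalyst for absolute configuration, which is a point of equality. On step economy, the alternative needs several more operations after its key step.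

Alternative 2: The cut runs through ring D itself, at C6b–C10a.
- **Forward step:** Thermolysis of the 4-alkynyl-4-hydroxycyclobutenone A3 would open the four-membered ring to an alkynyl ketene, which closes to the quinone A4 (Moore cyclization).
- **In its favour:** The substitution pattern of ring D is dictated by the cyclobutenone, so no question of aromatic regiochemistry arises. Here it is better than the chosen plan, which depends on graded phenol reactivity. The conditions are neutral, which suits the prenyl groups better than cationic chemistry.
- **Against it here:** The step creates no stereocentre. C6a and C11a must already be present in A3, so the asymmetric problem is only moved to a cis-3-ethynylchroman-4-ol. A4 has hydrogen at C7 and a methoxy group at C9, so ring E must still be annulated and an aryl methyl ether cleaved in the presence of two prenyl groups. The quinone must be reduced before ring C can close, and closure to a cyclopentenedione competes with quinone formation.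
- **Comparison:** On structure, the alternative builds ring D from scratch but leaves rings C and E to be made, whereas the chosen plan brings rings D and E in complete. On mechanism, the ring C closure at C11a is the same event in both plans, a point of equality. On step economy, the alternative is clearly longer.

Alternative 3: The cut is C6a–C6b together with C11a–O11.
- **Forward step:** The quinone A5 would be bound through its C1 carbonyl and methoxy oxygen to the titanium TADDOLate made from TiCl2(OiPr)2 (tetravalent titanium). The chromene A6 adds through C6a to the quinone CH para to the methoxy-bearing carbon, and the C11a cation is captured by the quinone oxygen, giving the pterocarpan A7.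
- **In its favour:** It is the most convergent of all. Rings A to D, with the cis fusion, arise in one step from two simple partners, and an enantioselective form with stoichiometric titanium TADDOLate has precedent for pterocarpans. In convergence it is better than the chosen plan, and in stereochemical precedent at least its equal.
- **Against it here:** A7 has hydrogen at C7, a free hydroxyl at C8 and a methyl ether at C9. Ring E is still missing. The methyl ether, needed for two-point binding to titanium, would have to be cleaved by reagents that also attack prenyl groups, the chromene or the C11a–O11 bond. Cyclobutane (2+2) adducts and the prenyl alkenes are competitors, and the chiral Lewis acid is stoichiometric.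
- **Comparison:** On structure, the alternative reaches the pterocarpan core faster but cannot deliver the C9 hydroxyl and ring E without hard late steps, whereas the chosen plan carries both through in masked form. On mechanism, both are stepwise cationic annulations in which an electron-rich alkene attacks an activated electrophile and an internal nucleophile closes the ring, so their chemoselectivity concerns are alike. On step economy, it is shorter up to the key step and longer after it.

Key step: step 10

Assumption: pterocarpan numbering is used for all intermediates. The sense of induction of the chiral anion in step 10 cannot be assigned in advance, so the catalyst enantiomer that delivers (R)-C6a is the one used and is written here as (S,S).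

## Route

Step 1
Reactants: 1 4-bromoresorcinol
Product: 2 2-bromo-5-(methoxymethoxy)phenol
Conditions: MOMCl (1.0 equiv), iPr2NEt, CH2Cl2, −20 → 0 °C
Reagents that add atoms: chloromethyl methyl ether, COCCl
Why: O-alkylation with an α-chloro ether under amine-base conditions; the hydroxyl para to bromine (future O5) is both the more nucleophilic and the less hindered, so the mono-ether at that oxygen should predominate and the minor isomer and bis-ether are removed by chromatography.

Step 2
Reactants: 2 2-bromo-5-(methoxymethoxy)phenol
Product: 3 [2-bromo-5-(methoxymethoxy)phenoxy]triisopropylsilane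
Conditions: TIPSCl, imidazole, DMF, rt
Reagents that add atoms: chlorotriisopropylsilane, CC(C)[Si](Cl)(C(C)C)C(C)C
Why: Imidazole-assisted silylation of a phenol; the bulky silyl group is placed next to C4, where it later steers the ring closure, and it goes on before a palladium coupling so that no aryllithium ortho to a silyl ether (silyl migration from O to C) is ever formed.

Step 3
Reactants: 3 [2-bromo-5-(methoxymethoxy)phenoxy]triisopropylsilane; 4 prenyl bromide (1-bromo-3-methylbut-2-ene)
Product: 6 [5-(methoxymethoxy)-2-(3-methylbut-2-enyl)phenoxy]triisopropylsilane (ring A fragment), via prenylzinc bromide 5 (not isolated)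
Conditions: 4, Zn dust, LiCl, THF, 0 °C; then 3, Pd(OAc)2 (2 mol%), CPhos (2-dicyclohexylphosphino-2',6'-bis(dimethylamino)biphenyl, 4 mol%), THF, rt
Reagents that add atoms: none
Why: Negishi coupling of an allylic zinc reagent with an aryl bromide; with a bulky dialkylbiarylphosphine the allylpalladium intermediate should reductively eliminate at the primary carbon, giving the linear prenyl arene, and the MOM and silyl ethers are inert.

Step 4
Reactants: 7 2,4,5-trihydroxybenzaldehyde; 8 3-chloro-3-methylbut-1-yne
Product: 9 2,5-dihydroxy-4-[(2-methylbut-3-yn-2-yl)oxy]benzaldehyde
Conditions: 8 (1.05 equiv), DBU (1.05 equiv), CuCl2·2H2O (1 mol%), MeCN, −10 → 0 °C, argon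
Reagents that add atoms: none
Why: Copper-catalysed propargylic etherification of a phenol; with one equivalent of base the hydroxyl para to the formyl group (O9) is the one ionised and alkylated, as in the selective 4-O-alkylation of catechol aldehydes, while the chelated O10a–H and O8–H remain.

Step 5
Reactants: 9 2,5-dihydroxy-4-[(2-methylbut-3-yn-2-yl)oxy]benzaldehyde
Product: 10 2,5-dihydroxy-4-[(2-methylbut-3-en-2-yl)oxy]benzaldehyde
Conditions: H2 (1 atm), Pd/CaCO3 poisoned with Pb(OAc)2, quinoline, EtOAc, rt
Reagents that add atoms: none
Why: Semihydrogenation of a terminal alkyne over poisoned palladium (Lindlar-type) stops at the alkene and leaves the aldehyde and the aryl ether untouched; it turns the first C5 unit into the 1,1-dimethylallyl ether needed for the prenyl group.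

Step 6
Reactants: 10 2,5-dihydroxy-4-[(2-methylbut-3-en-2-yl)oxy]benzaldehyde; 8 3-chloro-3-methylbut-1-yne
Product: 11 2-hydroxy-4-[(2-methylbut-3-en-2-yl)oxy]-5-[(2-methylbut-3-yn-2-yl)oxy]benzaldehyde
Conditions: 8 (1.3 equiv), DBU (1.3 equiv), CuCl2·2H2O (1 mol%), MeCN, 0 °C, argon
Reagents that add atoms: none
Why: The same copper-catalysed propargylic etherification; the free O8–H should react in preference to the hydroxyl hydrogen-bonded to the formyl group, as in the selective 5-O-alkylation of 2,5-dihydroxybenzaldehydes.

Step 7
Reactants: 11 2-hydroxy-4-[(2-methylbut-3-en-2-yl)oxy]-5-[(2-methylbut-3-yn-2-yl)oxy]benzaldehyde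
Product: 13 6,8-dihydroxy-2,2-dimethyl-7-(3-methylbut-2-enyl)-2H-chromene-5-carbaldehyde, via C-prenylated propargyl ether 12 (not isolated)
Conditions: N,N-diethylaniline, 120 °C, then 170 °C, argon
Reagents that add atoms: none
Why: Two aromatic Claisen rearrangements in sequence: the 1,1-dimethylallyl ether shifts to its only free ortho carbon (C10) and gives the normal prenyl group of 12, then the propargyl ether shifts to C7 and the allenyl phenol closes by 1,5-hydrogen shift and oxa-6π electrocyclisation to the 2H-chromene. The regiochemistry is forced because the other ortho position of each ether carries oxygen.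

Step 8
Reactants: 13 6,8-dihydroxy-2,2-dimethyl-7-(3-methylbut-2-enyl)-2H-chromene-5-carbaldehyde
Product: 14 6,8-bis(tert-butyldimethylsilyloxy)-2,2-dimethyl-7-(3-methylbut-2-enyl)-2H-chromene-5-carbaldehyde
Conditions: TBSOTf (2.5 equiv), 2,6-lutidine, CH2Cl2, 0 °C → rt
Reagents that add atoms: tert-butyldimethylsilyl trifluoromethanesulfonate, CC(C)(C)[Si](C)(C)OS(=O)(=O)C(F)(F)F
Why: A silyl triflate with a hindered pyridine base silylates both di-ortho-substituted phenols, including the one hydrogen-bonded to the aldehyde; excess base keeps the medium free of acid that could cyclise the prenyl phenol.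

Step 9
Reactants: 14 6,8-bis(tert-butyldimethylsilyloxy)-2,2-dimethyl-7-(3-methylbut-2-enyl)-2H-chromene-5-carbaldehyde
Product: 15 (E)-6,8-bis(tert-butyldimethylsilyloxy)-5-(2-methoxyethenyl)-2,2-dimethyl-7-(3-methylbut-2-enyl)-2H-chromene (ring D/E fragment)
Conditions: Ph3P(CH2OMe)Cl, NaHMDS, THF, 0 °C; then 14, 0 °C → rt; E isomer isolated on AgNO3-impregnated, Et3N-deactivated silica
Reagents that add atoms: (methoxymethyl)triphenylphosphonium chloride, COC[P+](c1ccccc1)(c1ccccc1)c1ccccc1.[Cl-]
Why: Wittig methoxymethylenation of a hindered aromatic aldehyde; the reaction is not expected to be stereoselective, so the E isomer is separated to give the key step a single alkene geometry.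

Step 10
Reactants: 6 [5-(methoxymethoxy)-2-(3-methylbut-2-enyl)phenoxy]triisopropylsilane; 15 (E)-6,8-bis(tert-butyldimethylsilyloxy)-5-(2-methoxyethenyl)-2,2-dimethyl-7-(3-methylbut-2-enyl)-2H-chromene
Product: 16 (3R)-3-[6,8-bis(tert-butyldimethylsilyloxy)-2,2-dimethyl-7-(3-methylbut-2-enyl)-2H-chromen-5-yl]-4-methoxy-6-(3-methylbut-2-enyl)-7-(triisopropylsilyloxy)chromane (C6a as in the target; both C11a epimers)
Conditions: (S,S)-IDPi acid (imidodiphosphorimidate from two 3,3'-diaryl-BINOL units, N-triflyl; 5 mol%), allyltrimethylsilane (1.2 equiv), 15 (1.3 equiv), toluene, −78 °C, slow addition of 6; Et3N quench at −78 °C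
Reagents that add atoms: none
Why: Proposed new method: the silylated imidodiphosphorimidate (Me3Si+ paired with the chiral anion, formed from the acid and allyltrimethylsilane) should abstract methoxide from the O,O-acetal of 6 to give the O5=C6H2 cation as a contact ion pair, the β-carbon of 15 (C6a) should add to it (C6–C6a) and the resulting methoxy-oxocarbenium ion at C11a should be captured by ring A at C11b (C11a–C11b), a stepwise cationic (4+2); the closest known reaction types are the Lewis acid-promoted oxa-Povarov reaction of aryloxy-substituted oxocarbenium ions with alkenes, established in racemic form with stoichiometric SnCl4, and imidodiphosphorimidate counteranion control of oxocarbenium additions under silylium catalysis. Ring B is closed by a six-membered Friedel–Crafts alkylation that is exo with respect to the C11a=O+ bond. C6a is created in the C–C bond-forming step and its configuration is controlled by the confined chiral anion, which is expected to expose one face of the enol ether β-carbon to the small, achiral methylene electrophile; the small size of that electrophile is what allows bond formation next to the di-ortho-substituted ring D. C11a is formed under substrate control (aryl and methoxy trans is expected to prevail) and needs no control because it is ionised again in step 11. Chemoselectivity rests on the enol ether being by far the strongest π-nucleophile present, ahead of the prenyl groups, the chromene alkene and the allylsilane, and it is supported by adding 6 slowly to an excess of 15 so that the cation does not alkylate ring A of a second molecule. Closure goes to C11b and not to C4 because C4 lies between O5 and the triisopropylsilyloxy group, whereas C11b is para to that group and unhindered. The allylsilane converts the proton released on rearomatisation back into the silylium ion pair with loss of propene, so neither free acid nor methanol accumulates, which should protect the geometry of 15, the C6a–H bond of the oxocarbenium ion and the C11a ether of 16. If the C10a silyl ether closed ring C prematurely, the resulting pterocarpan would still converge on 18 in step 11.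

Step 11
Reactants: 16 (3R)-3-[6,8-bis(tert-butyldimethylsilyloxy)-2,2-dimethyl-7-(3-methylbut-2-enyl)-2H-chromen-5-yl]-4-methoxy-6-(3-methylbut-2-enyl)-7-(triisopropylsilyloxy)chromane
Product: 18 lespecyrtin E3, via desilylated triphenol 17 (not isolated)
Conditions: Bu4NF, AcOH, THF, 0 °C; aqueous work-up; then PPTS (cat.), CH2Cl2, rt, argon
Reagents that add atoms: none
Why: Buffered fluoride cleaves the three aryl silyl ethers; mild acid then ionises the C11a methyl ether to a cation stabilised by the para C3 hydroxyl and O5 (para-quinone methide character), and the C10a hydroxyl closes ring C by 5-exo attack. Only the cis ring fusion is accessible, so C11a is set as R by the existing C6a centre, which is not touched.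

## Compound list

1 | 4-bromoresorcinol (4-bromobenzene-1,3-diol) | Oc1ccc(Br)c(O)c1 | starting material
2 | 2-bromo-5-(methoxymethoxy)phenol | COCOc1ccc(Br)c(O)c1 | intermediate
3 | [2-bromo-5-(methoxymethoxy)phenoxy]triisopropylsilane | COCOc1ccc(Br)c(O[Si](C(C)C)(C(C)C)C(C)C)c1 | intermediate
4 | prenyl bromide (1-bromo-3-methylbut-2-ene) | CC(C)=CCBr | starting material
5 | prenylzinc bromide | CC(C)=CC[Zn]Br | intermediate
6 | [5-(methoxymethoxy)-2-(3-methylbut-2-enyl)phenoxy]triisopropylsilane | COCOc1ccc(CC=C(C)C)c(O[Si](C(C)C)(C(C)C)C(C)C)c1 | intermediate
7 | 2,4,5-trihydroxybenzaldehyde | O=Cc1cc(O)c(O)cc1O | starting material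
8 | 3-chloro-3-methylbut-1-yne | CC(C)(Cl)C#C | starting material
9 | 2,5-dihydroxy-4-[(2-methylbut-3-yn-2-yl)oxy]benzaldehyde | O=Cc1cc(O)c(OC(C)(C)C#C)cc1O | intermediate
10 | 2,5-dihydroxy-4-[(2-methylbut-3-en-2-yl)oxy]benzaldehyde | O=Cc1cc(O)c(OC(C)(C)C=C)cc1O | intermediate
11 | 2-hydroxy-4-[(2-methylbut-3-en-2-yl)oxy]-5-[(2-methylbut-3-yn-2-yl)oxy]benzaldehyde | O=Cc1cc(OC(C)(C)C#C)c(OC(C)(C)C=C)cc1O | intermediate
12 | 2,4-dihydroxy-3-(3-methylbut-2-enyl)-5-[(2-methylbut-3-yn-2-yl)oxy]benzaldehyde | O=Cc1cc(OC(C)(C)C#C)c(O)c(CC=C(C)C)c1O | intermediate
13 | 6,8-dihydroxy-2,2-dimethyl-7-(3-methylbut-2-enyl)-2H-chromene-5-carbaldehyde | O=Cc1c2C=CC(C)(C)Oc2c(O)c(CC=C(C)C)c1O | intermediate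
14 | 6,8-bis(tert-butyldimethylsilyloxy)-2,2-dimethyl-7-(3-methylbut-2-enyl)-2H-chromene-5-carbaldehyde | O=Cc1c2C=CC(C)(C)Oc2c(O[Si](C)(C)C(C)(C)C)c(CC=C(C)C)c1O[Si](C)(C)C(C)(C)C | intermediate
15 | (E)-6,8-bis(tert-butyldimethylsilyloxy)-5-(2-methoxyethenyl)-2,2-dimethyl-7-(3-methylbut-2-enyl)-2H-chromene | CO/C=C/c1c2C=CC(C)(C)Oc2c(O[Si](C)(C)C(C)(C)C)c(CC=C(C)C)c1O[Si](C)(C)C(C)(C)C | intermediate
16 | (3R)-3-[6,8-bis(tert-butyldimethylsilyloxy)-2,2-dimethyl-7-(3-methylbut-2-enyl)-2H-chromen-5-yl]-4-methoxy-6-(3-methylbut-2-enyl)-7-(triisopropylsilyloxy)chromane, C4 epimers | CC(C)=CCc1cc2c(cc1O[Si](C(C)C)(C(C)C)C(C)C)OC[C@@H](c1c3C=CC(C)(C)Oc3c(O[Si](C)(C)C(C)(C)C)c(CC=C(C)C)c1O[Si](C)(C)C(C)(C)C)C2OC | intermediate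
17 | (3R)-3-[6,8-dihydroxy-2,2-dimethyl-7-(3-methylbut-2-enyl)-2H-chromen-5-yl]-4-methoxy-6-(3-methylbut-2-enyl)chroman-7-ol, C4 epimers | CC(C)=CCc1cc2c(cc1O)OC[C@@H](c1c3C=CC(C)(C)Oc3c(O)c(CC=C(C)C)c1O)C2OC | intermediate
18 | lespecyrtin E3, (6aR,11aR)-3,9-dihydroxy-2,10-bis(3-methylbut-2-enyl)pterocarpan with a 2,2-dimethyl-2H-pyran fused at C7–C8 (oxygen on C8) | CC(C)=CCc1cc2c(cc1O)OC[C@H]1c3c4c(c(O)c(CC=C(C)C)c3O[C@@H]21)OC(C)(C)C=C4 | target

## Step count and least certain steps

Total step count: 11. Longest linear sequence: 8 (steps 4 to 11). Ring A takes steps 1 to 3.

**Step 10 (key step).**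
- **Risk:** Facial discrimination at C6a by the anion may be insufficient in this new substrate class. The C6a configuration may erode through reversible proton loss from the C11a oxocarbenium ion before ring closure, or through re-ionisation of the product and elimination toward the isoflav-3-ene. The aryloxymethyl cation may also be diverted by the allylsilane or by ring A of a second molecule.
- **Fallback (known chemistry):** Setting out from 6 and 15, the racemic Lewis acid-promoted oxa-Povarov reaction with stoichiometric SnCl4 (CH2Cl2, −78 °C) would give the racemic 4-methoxyisoflavan F1. F1 would be carried through the conditions of step 11 to racemic lespecyrtin E3 F2, which has only two stereoisomers. The enantiomers would be separated by preparative chromatography on a chiral stationary phase, and the fallback comes back to the route at 18.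

**Step 7.**
- **Risk:** The tertiary ethers may fragment by ionisation before they rearrange, and the ortho-prenyl phenol may react further (abnormal Claisen rearrangement, chroman formation) at the temperature the propargyl ether needs.
- **Fallback:** Setting out from 11, the allyl ether would be rearranged alone at about 60 °C with Eu(fod)3 (europium tris(6,6,7,7,8,8,8-heptafluoro-2,2-dimethyloctane-3,5-dionate)) in CHCl3, and 12 would be isolated. Silylation with TBSOTf and 2,6-lutidine would give the bis-silyl propargyl ether F3. The chromene would then be closed at room temperature by 6-endo hydroarylation of the alkyne with Ph3PAuNTf2 in CH2Cl2, a metal-catalysed ring closure in place of the pericyclic cascade. The fallback comes back to the route at 14.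

**Step 9.**
- **Risk:** The olefination may lack geometric control, with loss of material on separation, and the hindered electron-rich enol ether may partly hydrolyse on silica.
- **Fallback:** Setting out from 14, Takai–Utimoto olefination with Cl2CHBpin, CrCl2 and LiI in THF would give the (E)-alkenylboronic ester F4 with the geometry fixed by the reaction. Chan–Lam–Evans etherification with methanol (Cu(OAc)2, Et3N, air) would replace boron by methoxy with retention. The fallback comes back to the route at 15.

**Step 1.**
- **Risk:** Regioselectivity between the two hydroxyls may be incomplete, and bis-alkylation may occur.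
- **Fallback:** Setting out from 1, acylation with pivaloyl chloride and pyridine at low temperature would mark the less hindered, more nucleophilic hydroxyl as the mono-pivalate F5. Silylation of the remaining hydroxyl with TIPSOTf and 2,6-lutidine would give the silyl ether pivalate F6. Reductive removal of the ester with DIBAL-H (toluene, −78 °C) would give the silyloxyphenol F7, and MOMCl with iPr2NEt would then give the MOM ether. The fallback comes back to the route at 3.

**Step 11.**
- **Risk:** The C11a cation may lose the C6a proton, the ortho-prenyl phenols may cyclise under acid, and the free triphenol may oxidise in air.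
- **Fallback:** Setting out from 16, the order would be reversed. A catalytic amount of TMSOTf with 2,6-di-tert-butyl-4-methylpyridine (CH2Cl2, −78 °C) would ionise the C11a ether while all phenols are still silylated, and the C10a silyl ether oxygen would close ring C with transfer of its silyl group to methoxide, giving the bis-silyl pterocarpan F8. Bu4NF buffered with AcOH would then remove the two remaining silyl groups. The fallback comes back to the route at 18.

## Further compounds

F1 | step 10 | racemic 3-[6,8-bis(tert-butyldimethylsilyloxy)-2,2-dimethyl-7-(3-methylbut-2-enyl)-2H-chromen-5-yl]-4-methoxy-6-(3-methylbut-2-enyl)-7-(triisopropylsilyloxy)chromane, all stereoisomers | CC(C)=CCc1cc2c(cc1O[Si](C(C)C)(C(C)C)C(C)C)OCC(c1c3C=CC(C)(C)Oc3c(O[Si](C)(C)C(C)(C)C)c(CC=C(C)C)c1O[Si](C)(C)C(C)(C)C)C2OC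
F2 | step 10 | racemic lespecyrtin E3, cis (6aR*,11aR*) | CC(C)=CCc1cc2c(cc1O)OCC1c3c4c(c(O)c(CC=C(C)C)c3OC21)OC(C)(C)C=C4
F3 | step 7 | 2,4-bis(tert-butyldimethylsilyloxy)-3-(3-methylbut-2-enyl)-5-[(2-methylbut-3-yn-2-yl)oxy]benzaldehyde | O=Cc1cc(OC(C)(C)C#C)c(O[Si](C)(C)C(C)(C)C)c(CC=C(C)C)c1O[Si](C)(C)C(C)(C)C
F4 | step 9 | (E)-2-[2-[6,8-bis(tert-butyldimethylsilyloxy)-2,2-dimethyl-7-(3-methylbut-2-enyl)-2H-chromen-5-yl]ethenyl]-4,4,5,5-tetramethyl-1,3,2-dioxaborolane | CC1(C)OB(/C=C/c2c3C=CC(C)(C)Oc3c(O[Si](C)(C)C(C)(C)C)c(CC=C(C)C)c2O[Si](C)(C)C(C)(C)C)OC1(C)C
F5 | step 1 | 4-bromo-3-hydroxyphenyl 2,2-dimethylpropanoate | CC(C)(C)C(=O)Oc1ccc(Br)c(O)c1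
F6 | step 1 | 4-bromo-3-(triisopropylsilyloxy)phenyl 2,2-dimethylpropanoate | CC(C)(C)C(=O)Oc1ccc(Br)c(O[Si](C(C)C)(C(C)C)C(C)C)c1
F7 | step 1 | 4-bromo-3-(triisopropylsilyloxy)phenol | Oc1ccc(Br)c(O[Si](C(C)C)(C(C)C)C(C)C)c1
F8 | step 11 | (6aR,11aR)-9-(tert-butyldimethylsilyloxy)-3-(triisopropylsilyloxy) derivative of lespecyrtin E3 | CC(C)=CCc1cc2c(cc1O[Si](C(C)C)(C(C)C)C(C)C)OC[C@H]1c3c4c(c(O[Si](C)(C)C(C)(C)C)c(CC=C(C)C)c3O[C@@H]21)OC(C)(C)C=C4
A1 | alternative 1 | methyl 2-diazo-2-[2-[[2-(methoxymethoxy)-5-(3-methylbut-2-enyl)-4-(triisopropylsilyloxy)phenyl]methoxy]-5-(methoxymethoxy)-3-(3-methylbut-2-enyl)-4-(triisopropylsilyloxy)phenyl]acetate | COC(=O)C(=[N+]=[N-])c1cc(OCOC)c(O[Si](C(C)C)(C(C)C)C(C)C)c(CC=C(C)C)c1OCc1cc(CC=C(C)C)c(O[Si](C(C)C)(C(C)C)C(C)C)cc1OCOC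
A2 | alternative 1 | methyl cis-2-(ring A aryl)-2,3-dihydrobenzofuran-3-carboxylate with C6a and C11a as in the target | COC(=O)[C@H]1c2cc(OCOC)c(O[Si](C(C)C)(C(C)C)C(C)C)c(CC=C(C)C)c2O[C@H]1c1cc(CC=C(C)C)c(O[Si](C(C)C)(C(C)C)C(C)C)cc1OCOC
A3 | alternative 2 | 4-hydroxy-3-methoxy-2-(3-methylbut-2-enyl)-4-[(cis-4-(tert-butyldimethylsilyloxy)-6-(3-methylbut-2-enyl)-7-(triisopropylsilyloxy)chroman-3-yl)ethynyl]cyclobut-2-en-1-one | COC1=C(CC=C(C)C)C(=O)C1(O)C#C[C@@H]1COc2cc(O[Si](C(C)C)(C(C)C)C(C)C)c(CC=C(C)C)cc2[C@@H]1O[Si](C)(C)C(C)(C)C
A4 | alternative 2 | 2-methoxy-3-(3-methylbut-2-enyl)-5-(cis-4-silyloxychroman-3-yl)-1,4-benzoquinone with C6a as in the target | CC(C)=CCc1cc2c(cc1O[Si](C(C)C)(C(C)C)C(C)C)OC[C@@H](C1=CC(=O)C(OC)=C(CC=C(C)C)C1=O)[C@H]2O[Si](C)(C)C(C)(C)C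
A5 | alternative 3 | 2-methoxy-3-(3-methylbut-2-enyl)-1,4-benzoquinone | COC1=C(CC=C(C)C)C(=O)C=CC1=O
A6 | alternative 3 | 6-(3-methylbut-2-enyl)-7-(triisopropylsilyloxy)-2H-chromene | CC(C)=CCc1cc2C=CCOc2cc1O[Si](C(C)C)(C(C)C)C(C)C
A7 | alternative 3 | (6aR,11aR)-8-hydroxy-9-methoxy-2,10-bis(3-methylbut-2-enyl)-3-(triisopropylsilyloxy)pterocarpan | CC(C)=CCc1cc2c(cc1O[Si](C(C)C)(C(C)C)C(C)C)OC[C@H]1c3cc(O)c(OC)c(CC=C(C)C)c3O[C@@H]21
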